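**Plan**

- Numbering used: oxane ring O1, C2 (bears the acrylic acid; its α‑carbon is Cα), C3, C4, C5 (bears the trienyl chain), C6. Retrosynthetic cuts, in order: Cα=CH2 (Mannich methylenation); O1–C2 and C2=Cα (oxa‑Michael/Wittig on a lactol); C3–C4 and C5–C6 together; last, the bond between farnesyl C1 and a three‑carbon aldehyde unit.
- Enabling feature: in the oxane, C5 is a CH lying between C6H2–O1 and C4H2, and C4–C3–C2 is an unbranched run ending at the O‑bearing C2. C5 is therefore the α‑carbon of a latent C4 aldehyde that already carries the whole chain, so an enamine at C5 can take formaldehyde as C6 while the C4 carbonyl takes C3–C2 from a phosphorus ylide.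
- Forward order: chain aldehyde (steps 1–2); three‑component union of aldehyde, formaldehyde and ylide (step 3); saturation and lactone (step 4); lactol (step 5); the oxane ring closes last, at O1–C2 (step 6); methylene group and free acid (steps 7–8).
- Stereochemistry: C5 (S) from the (S)‑diarylprolinol silyl ether catalyst in step 3; C2 (R) from the reversible oxa‑Michael closure in step 6 (2,5‑trans, diequatorial chair); both (E)‑trisubstituted alkenes come unchanged from (2E,6E)‑farnesyl bromide.

Key step: step 3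

Remark: farnesyl bromide 1 is taken as the pure (2E,6E) isomer, and 2, 5 and 6 as purchased reagents (2 as its THF solution, 5 as 37% aqueous solution).

**Step 1**
Reactants: 1 (2E,6E)-1-bromo-3,7,11-trimethyldodeca-2,6,10-triene (farnesyl bromide); 2 [2-(1,3-dioxan-2-yl)ethyl]magnesium bromide
Product: 3 2-[(4E,8E)-5,9,13-trimethyltetradeca-4,8,12-trien-1-yl]-1,3-dioxane
Conditions: 2 (1.3 equiv), Li2CuCl4 (3 mol%), THF, −20 → 0 °C
Reagents that add atoms: none
Why: Kochi-type copper-catalysed coupling of a primary alkyl Grignard reagent with an allylic bromide, which in THF should take place at the primary allylic carbon (SN2, not SN2′), so that the (2E,6E) geometry is carried over and no stereocentre is formed.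

**Step 2**
Reactants: 3 2-[(4E,8E)-5,9,13-trimethyltetradeca-4,8,12-trien-1-yl]-1,3-dioxane
Product: 4 (5E,9E)-6,10,14-trimethylpentadeca-5,9,13-trienal
Conditions: 2 M aq HCl, THF, 45 °C
Reagents that add atoms: water, O
Why: Acid-catalysed acetal hydrolysis; dilute aqueous acid at moderate temperature should leave the three trisubstituted alkenes untouched.

**Step 3**
Reactants: 4 (5E,9E)-6,10,14-trimethylpentadeca-5,9,13-trienal; 5 formaldehyde; 6 methyl (triphenylphosphoranylidene)acetate
Product: 8 methyl (2E,4S,7E,11E)-4-(hydroxymethyl)-8,12,16-trimethylheptadeca-2,7,11,15-tetraenoate, via hydroxy aldehyde 7 (not isolated)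
Conditions: 5 (3 equiv), (S)-2-[diphenyl(trimethylsilyloxy)methyl]pyrrolidine (20 mol%), aq NaH2PO4/Na2HPO4 (pH 7), toluene, rt; aqueous phase removed; then 6 (2 equiv), toluene, 0 °C → rt
Reagents that add atoms: none
Why: Aldehyde 4 and the secondary amine form the (E)-enamine, whose C5 adds to formaldehyde on the face not screened by the diphenyl(silyloxy)methyl group (the Si face of C5) to make C5–C6; hydrolysis of the iminium ion releases (R)-7 and the catalyst, and the stabilised ylide 6 then converts the C4 carbonyl of 7 through an oxaphosphetane into the (E)-C3=C4 bond before 7 can enolise or lose water. The closest known reaction type is the amine-catalysed enamine α-hydroxymethylation of aldehydes with aqueous formaldehyde, combined with Wittig trapping of the labile β-hydroxy aldehyde in the same flask. No ring is closed in this step, but C6–OH and the C2 ester are now placed 1,5 to each other for the later closures. The new stereocentre C5 is under catalyst control (the (S)-catalyst should give the configuration that becomes 5S in the target), and the C3=C4 geometry set by the stabilised ylide is erased in step 4. The step needs enantiofacial selectivity, mono- rather than bis-hydroxymethylation and chemoselectivity against the chain alkenes: 4 has a single enolisable CH2, the bulky catalyst disfavours a second addition at the now tertiary C5, and isolated trisubstituted alkenes react neither with enamines nor with ylide 6.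

**Step 4**
Reactants: 8 methyl (2E,4S,7E,11E)-4-(hydroxymethyl)-8,12,16-trimethylheptadeca-2,7,11,15-tetraenoate
Product: 10 (5S)-5-[(3E,7E)-4,8,12-trimethyltrideca-3,7,11-trien-1-yl]oxan-2-one, via saturated hydroxy ester 9 (not isolated)
Conditions: Mg (10 equiv), MeOH, 0 °C → rt; aq NH4Cl; then pyridinium p-toluenesulfonate (cat.), toluene, 60 °C
Reagents that add atoms: none
Why: Dissolving-metal conjugate reduction (Mg/MeOH) acts by electron transfer only on the conjugated C3=C4 bond, leaving the isolated alkenes and the γ-stereocentre C5 untouched, and the δ-hydroxy ester then closes to the six-membered lactone by acid-catalysed transesterification.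

**Step 5**
Reactants: 10 (5S)-5-[(3E,7E)-4,8,12-trimethyltrideca-3,7,11-trien-1-yl]oxan-2-one
Product: 12 (5S)-5-[(3E,7E)-4,8,12-trimethyltrideca-3,7,11-trien-1-yl]oxan-2-ol (both anomers), via aluminium hemiacetal 11 (not isolated)
Conditions: i-Bu2AlH (1.1 equiv), CH2Cl2, −78 °C; aq potassium sodium tartrate
Reagents that add atoms: none
Why: Partial reduction of a δ-lactone with i-Bu2AlH at −78 °C should stop at the tetrahedral aluminium hemiacetal, which gives the lactol on hydrolysis; C5 is not affected.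

**Step 6**
Reactants: 12 (5S)-5-[(3E,7E)-4,8,12-trimethyltrideca-3,7,11-trien-1-yl]oxan-2-ol; 6 methyl (triphenylphosphoranylidene)acetate
Product: 14 methyl 2-{(2R,5S)-5-[(3E,7E)-4,8,12-trimethyltrideca-3,7,11-trien-1-yl]oxan-2-yl}acetate, via hydroxy enoate 13 (not isolated)
Conditions: 6 (1.5 equiv), toluene, 80 °C; then KOt-Bu (0.2 equiv), THF, 0 °C → rt
Reagents that add atoms: none
Why: Wittig olefination of the open hydroxy aldehyde form of 12 followed by 6-exo-trig intramolecular oxa-Michael addition, which is reversible under KOt-Bu, so that C2 should settle under thermodynamic control as the 2,5-trans (diequatorial chair) isomer, 2R.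

**Step 7**
Reactants: 14 methyl 2-{(2R,5S)-5-[(3E,7E)-4,8,12-trimethyltrideca-3,7,11-trien-1-yl]oxan-2-yl}acetate
Product: 18 methyl 2-{(2R,5S)-5-[(3E,7E)-4,8,12-trimethyltrideca-3,7,11-trien-1-yl]oxan-2-yl}prop-2-enoate, via lithium enolate 15 (not isolated), via Mannich base 16 (not isolated), via ammonium iodide 17 (not isolated)
Conditions: LiN(i-Pr)2 (1.15 equiv), THF, −78 °C; [Me2N=CH2]I (2 equiv), −78 °C → rt; MeI (excess), rt; DBU, rt
Reagents that add atoms: N,N-dimethylmethaniminium iodide (Eschenmoser's salt), C=[N+](C)C.[I-]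
Why: Ester enolate Mannich reaction followed by exhaustive N-methylation and E1cB loss of trimethylamine (α-methylenation); the epimeric centre formed at Cα in 16 is destroyed in the elimination and C2 and C5 are not involved.

**Step 8**
Reactants: 18 methyl 2-{(2R,5S)-5-[(3E,7E)-4,8,12-trimethyltrideca-3,7,11-trien-1-yl]oxan-2-yl}prop-2-enoate
Product: 20 rhopaloic acid A, 2-{(2R,5S)-5-[(3E,7E)-4,8,12-trimethyltrideca-3,7,11-trien-1-yl]oxan-2-yl}prop-2-enoic acid, via lithium carboxylate 19 (not isolated)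
Conditions: LiOH·H2O (3 equiv), THF–H2O, rt; then 1 M aq HCl to pH 3
Reagents that add atoms: lithium hydroxide, [Li+].[OH-]
Why: Saponification of the methyl ester; the α-substituted acrylate has no enolisable α-hydrogen, so neither C2 nor C5 should epimerise.

**Compound list**

1 | (2E,6E)-1-bromo-3,7,11-trimethyldodeca-2,6,10-triene (farnesyl bromide) | BrC/C=C(\C)CC/C=C(\C)CCC=C(C)C | starting material
2 | [2-(1,3-dioxan-2-yl)ethyl]magnesium bromide | Br[Mg]CCC1OCCCO1 | starting material
3 | 2-[(4E,8E)-5,9,13-trimethyltetradeca-4,8,12-trien-1-yl]-1,3-dioxane | C1COC(CCC/C=C(\C)CC/C=C(\C)CCC=C(C)C)OC1 | intermediate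
4 | (5E,9E)-6,10,14-trimethylpentadeca-5,9,13-trienal | O=CCCC/C=C(\C)CC/C=C(\C)CCC=C(C)C | intermediate
5 | formaldehyde | C=O | starting material
6 | methyl (triphenylphosphoranylidene)acetate | COC(=O)C=P(c1ccccc1)(c1ccccc1)c1ccccc1 | starting material
7 | (2R,5E,9E)-2-(hydroxymethyl)-6,10,14-trimethylpentadeca-5,9,13-trienal | O=C[C@@H](CO)CC/C=C(\C)CC/C=C(\C)CCC=C(C)C | intermediate
8 | methyl (2E,4S,7E,11E)-4-(hydroxymethyl)-8,12,16-trimethylheptadeca-2,7,11,15-tetraenoate | COC(=O)/C=C/[C@@H](CO)CC/C=C(\C)CC/C=C(\C)CCC=C(C)C | intermediate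
9 | methyl (4S,7E,11E)-4-(hydroxymethyl)-8,12,16-trimethylheptadeca-7,11,15-trienoate | COC(=O)CC[C@@H](CO)CC/C=C(\C)CC/C=C(\C)CCC=C(C)C | intermediate
10 | (5S)-5-[(3E,7E)-4,8,12-trimethyltrideca-3,7,11-trien-1-yl]oxan-2-one | O=C1CC[C@H](CC/C=C(\C)CC/C=C(\C)CCC=C(C)C)CO1 | intermediate
11 | bis(2-methylpropyl)aluminium hemiacetal of 10, {(5S)-5-[(3E,7E)-4,8,12-trimethyltrideca-3,7,11-trien-1-yl]oxan-2-yl}oxy-bis(2-methylpropyl)alumane | CC(C)C[Al](CC(C)C)OC1CC[C@H](CC/C=C(\C)CC/C=C(\C)CCC=C(C)C)CO1 | intermediate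
12 | (5S)-5-[(3E,7E)-4,8,12-trimethyltrideca-3,7,11-trien-1-yl]oxan-2-ol (both anomers) | OC1CC[C@H](CC/C=C(\C)CC/C=C(\C)CCC=C(C)C)CO1 | intermediate
13 | methyl (2E,6R,9E,13E)-6-(hydroxymethyl)-10,14,18-trimethylnonadeca-2,9,13,17-tetraenoate | COC(=O)/C=C/CC[C@@H](CO)CC/C=C(\C)CC/C=C(\C)CCC=C(C)C | intermediate
14 | methyl 2-{(2R,5S)-5-[(3E,7E)-4,8,12-trimethyltrideca-3,7,11-trien-1-yl]oxan-2-yl}acetate | COC(=O)C[C@H]1CC[C@H](CC/C=C(\C)CC/C=C(\C)CCC=C(C)C)CO1 | intermediate
15 | lithium 1-methoxy-2-{(2R,5S)-5-[(3E,7E)-4,8,12-trimethyltrideca-3,7,11-trien-1-yl]oxan-2-yl}ethen-1-olate | [Li+].[O-]C(OC)=C[C@H]1CC[C@H](CC/C=C(\C)CC/C=C(\C)CCC=C(C)C)CO1 | intermediate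
16 | methyl 3-(dimethylamino)-2-{(2R,5S)-5-[(3E,7E)-4,8,12-trimethyltrideca-3,7,11-trien-1-yl]oxan-2-yl}propanoate (both epimers at the propanoate C2) | COC(=O)C(CN(C)C)[C@H]1CC[C@H](CC/C=C(\C)CC/C=C(\C)CCC=C(C)C)CO1 | intermediate
17 | (3-methoxy-3-oxo-2-{(2R,5S)-5-[(3E,7E)-4,8,12-trimethyltrideca-3,7,11-trien-1-yl]oxan-2-yl}propyl)trimethylammonium iodide | [I-].COC(=O)C(C[N+](C)(C)C)[C@H]1CC[C@H](CC/C=C(\C)CC/C=C(\C)CCC=C(C)C)CO1 | intermediate
18 | methyl 2-{(2R,5S)-5-[(3E,7E)-4,8,12-trimethyltrideca-3,7,11-trien-1-yl]oxan-2-yl}prop-2-enoate | COC(=O)C(=C)[C@H]1CC[C@H](CC/C=C(\C)CC/C=C(\C)CCC=C(C)C)CO1 | intermediate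
19 | lithium 2-{(2R,5S)-5-[(3E,7E)-4,8,12-trimethyltrideca-3,7,11-trien-1-yl]oxan-2-yl}prop-2-enoate | [Li+].[O-]C(=O)C(=C)[C@H]1CC[C@H](CC/C=C(\C)CC/C=C(\C)CCC=C(C)C)CO1 | intermediate
20 | rhopaloic acid A, 2-{(2R,5S)-5-[(3E,7E)-4,8,12-trimethyltrideca-3,7,11-trien-1-yl]oxan-2-yl}prop-2-enoic acid | C=C(C(=O)O)[C@H]1CC[C@H](CC/C=C(\C)CC/C=C(\C)CCC=C(C)C)CO1 | target

**Step count and risks**

Total step count: 8. Longest linear sequence: 8 steps (1 → 20).

Steps most likely to fail:

**Step 3.** The β-hydroxy aldehyde 7 may lose its C5 configuration by enolisation, or lose water to the 2-methylene aldehyde, before the ylide has captured the carbonyl group; facial discrimination in the enamine addition may also be incomplete. Fallback, setting out from 4 and returning at 9: condensation of 4 with (S)-1-amino-2-(methoxymethyl)pyrrolidine should give the hydrazone (1E,5E,9E)-N-[(2S)-2-(methoxymethyl)pyrrolidin-1-yl]-6,10,14-trimethylpentadeca-5,9,13-trien-1-imine F1. Deprotonation with LiN(i-Pr)2 (THF, 0 °C) gives the azaenolate lithium [(2S)-2-(methoxymethyl)pyrrolidin-1-yl][(1E,5E,9E)-6,10,14-trimethylpentadeca-1,5,9,13-tetraen-1-yl]azanide F2. At −100 → −78 °C this adds in a Michael reaction to methyl acrylate, on the face left open by the lithium-chelating methoxymethyl group, to give methyl (4S,7E,11E)-4-[(E)-{[(2S)-2-(methoxymethyl)pyrrolidin-1-yl]imino}methyl]-8,12,16-trimethylheptadeca-7,11,15-trienoate F3. Two-phase hydrolysis with saturated aqueous oxalic acid and ether releases the auxiliary and methyl (4S,7E,11E)-4-formyl-8,12,16-trimethylheptadeca-7,11,15-trienoate F4, whose aldehyde is reduced at once with NaBH4 (MeOH, 0 °C) to 9, which is lactonised as in step 4. Here C5 is the same α-carbon of 4, but the carbonyl carbon of 4 becomes C6 and C4–C3–C2 come from the acrylate, so neither formaldehyde nor the labile aldehyde 7 is needed, and C5 is set by a stoichiometric auxiliary.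

**Step 7.** The ester enolate 15 may expel the ring oxygen (β-elimination with ring opening), which costs material and can scramble C2 on re-closure, and the aminomethylation may stay incomplete. Fallback, setting out from 12 and returning at 20: Knoevenagel condensation of 12 with dimethyl malonate (piperidinium acetate, toluene, 80 °C) should give dimethyl 2-[(4S,7E,11E)-4-(hydroxymethyl)-8,12,16-trimethylheptadeca-7,11,15-trien-1-ylidene]propanedioate F5. This closes in the same flask by reversible oxa-Michael addition to the trans product dimethyl 2-{(2R,5S)-5-[(3E,7E)-4,8,12-trimethyltrideca-3,7,11-trien-1-yl]oxan-2-yl}propanedioate F6. Saponification (KOH, MeOH–H2O, then acid) gives 2-{(2R,5S)-5-[(3E,7E)-4,8,12-trimethyltrideca-3,7,11-trien-1-yl]oxan-2-yl}propanedioic acid F7. Decarboxylative Mannich methylenation of this malonic acid (paraformaldehyde, Et2NH, EtOAc, reflux) gives 20 directly, with no strongly basic ester enolate involved.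

**Step 6.** Equilibration of the oxa-Michael addition may stay incomplete and leave too much of the kinetically formed 2,5-cis isomer, or the base may oligomerise enoate 13. Fallback, setting out from 10 and returning at 14: methyl acetate is deprotonated with LiN(i-Pr)2 (THF, −78 °C) to lithium 1-methoxyethen-1-olate F8, which adds to the lactone carbonyl of 10 to give the hemiketal methyl 2-{(5S)-2-hydroxy-5-[(3E,7E)-4,8,12-trimethyltrideca-3,7,11-trien-1-yl]oxan-2-yl}acetate F9. Ionic reduction (Et3SiH, BF3·OEt2, CH2Cl2, −78 °C) passes through the C2 oxocarbenium ion, which should take hydride axially on the half-chair that keeps the C5 chain pseudo-equatorial, giving the 2,5-trans ester 14 under kinetic control.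

**Further compounds**

F1 | step 3 | (1E,5E,9E)-N-[(2S)-2-(methoxymethyl)pyrrolidin-1-yl]-6,10,14-trimethylpentadeca-5,9,13-trien-1-imine | COC[C@@H]1CCCN1/N=C/CCC/C=C(\C)CC/C=C(\C)CCC=C(C)C
F2 | step 3 | lithium [(2S)-2-(methoxymethyl)pyrrolidin-1-yl][(1E,5E,9E)-6,10,14-trimethylpentadeca-1,5,9,13-tetraen-1-yl]azanide | [Li+].COC[C@@H]1CCCN1[N-]/C=C/CC/C=C(\C)CC/C=C(\C)CCC=C(C)C
F3 | step 3 | methyl (4S,7E,11E)-4-[(E)-{[(2S)-2-(methoxymethyl)pyrrolidin-1-yl]imino}methyl]-8,12,16-trimethylheptadeca-7,11,15-trienoate | COC[C@@H]1CCCN1/N=C/[C@H](CCC(=O)OC)CC/C=C(\C)CC/C=C(\C)CCC=C(C)C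
F4 | step 3 | methyl (4S,7E,11E)-4-formyl-8,12,16-trimethylheptadeca-7,11,15-trienoate | O=C[C@H](CCC(=O)OC)CC/C=C(\C)CC/C=C(\C)CCC=C(C)C
F5 | step 7 | dimethyl 2-[(4S,7E,11E)-4-(hydroxymethyl)-8,12,16-trimethylheptadeca-7,11,15-trien-1-ylidene]propanedioate | COC(=O)C(=CCC[C@@H](CO)CC/C=C(\C)CC/C=C(\C)CCC=C(C)C)C(=O)OC
F6 | step 7 | dimethyl 2-{(2R,5S)-5-[(3E,7E)-4,8,12-trimethyltrideca-3,7,11-trien-1-yl]oxan-2-yl}propanedioate | COC(=O)C(C(=O)OC)[C@H]1CC[C@H](CC/C=C(\C)CC/C=C(\C)CCC=C(C)C)CO1
F7 | step 7 | 2-{(2R,5S)-5-[(3E,7E)-4,8,12-trimethyltrideca-3,7,11-trien-1-yl]oxan-2-yl}propanedioic acid | OC(=O)C(C(=O)O)[C@H]1CC[C@H](CC/C=C(\C)CC/C=C(\C)CCC=C(C)C)CO1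
F8 | step 6 | lithium 1-methoxyethen-1-olate | [Li+].[O-]C(=C)OC
F9 | step 6 | methyl 2-{(5S)-2-hydroxy-5-[(3E,7E)-4,8,12-trimethyltrideca-3,7,11-trien-1-yl]oxan-2-yl}acetate | COC(=O)CC1(O)CC[C@H](CC/C=C(\C)CC/C=C(\C)CCC=C(C)C)CO1
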